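The lactone is numbered O1, C2(=O), C3 (benzyl-bearing), C4 and C5H2, and the carbinol carbon is C7'. The plan cuts the lactone ring at C3–C4 and O1–C5. It exploits the fact that C7' and C5 are both gamma carbons of the same acid. The two-carbon acyl unit can therefore first hang on O7', as the iodoacetate of (S)-1-(3,4-dimethoxyphenyl)allyl alcohol. In one flask, a 5-exo iodine atom-transfer cyclisation joins C3 to C4 under control of C7'. KOSiMe3 then cuts the temporary acyl–O7' bond, and the freed carboxylate displaces iodide at C5. The guaiacylmethyl group enters last by trans-selective enolate alkylation.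

Key step: step 4

Step 1
Reactants: 1 3,4-dimethoxybenzaldehyde; 2 vinylmagnesium bromide
Product: 3 rac-1-(3,4-dimethoxyphenyl)prop-2-en-1-ol
Conditions: CH2=CHMgBr, THF, 0 °C; then sat. aq. NH4Cl
Reagents that add atoms: none
Why: Grignard 1,2-addition to the aldehyde should give the racemic aryl vinyl carbinol, whose stereocentre is sorted in step 2.

Step 2
Reactants: 3 rac-1-(3,4-dimethoxyphenyl)prop-2-en-1-ol
Product: 4 (S)-1-(3,4-dimethoxyphenyl)prop-2-en-1-ol
Conditions: immobilised Candida antarctica lipase B, vinyl acetate, MTBE, 30 °C, stopped just past half conversion; chromatography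
Reagents that add atoms: none
Why: In this enzymatic kinetic resolution by irreversible transesterification, the lipase (aryl in the large pocket, vinyl in the medium pocket) should acylate the (R)-enantiomer and leave (S)-4, which fixes C7'.

Step 3
Reactants: 4 (S)-1-(3,4-dimethoxyphenyl)prop-2-en-1-ol; 5 iodoacetic acid
Product: 6 (S)-1-(3,4-dimethoxyphenyl)prop-2-en-1-yl iodoacetate
Conditions: DCC, DMAP (cat.), CH2Cl2, −10 °C, dark; filtration through Et3N-washed silica
Reagents that add atoms: none
Why: Steglich esterification acylates O7' without touching the C7'–O bond, so the configuration is retained, and the cold neutral medium should keep the allylic benzylic ester from ionising.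

Step 4
Reactants: 6 (S)-1-(3,4-dimethoxyphenyl)prop-2-en-1-yl iodoacetate
Product: 9 (R)-4-[(S)-(3,4-dimethoxyphenyl)(trimethylsilyloxy)methyl]dihydrofuran-2(3H)-one, via trans-iodomethyl lactone 7 (not isolated), via potassium iodo carboxylate 8 (not isolated)
Conditions: (Bu3Sn)2 (10 mol %), solid K2CO3, PhH (0.01 M), sunlamp, 80 °C; cool, concentrate, then KOSiMe3 (1.3 equiv), 18-crown-6 (cat.), THF, 23 → 40 °C, same flask, no work-up in between
Reagents that add atoms: potassium trimethylsilanolate C[Si](C)(C)[O-].[K+]
Why: Bu3Sn radicals from photolysed (Bu3Sn)2 abstract iodine from 6, the acyl-stabilised primary radical adds 5-exo-trig to the inner vinyl carbon (C3–C4 bond, temporary lactone through O7'), and the new primary radical at C5 takes iodine from a further molecule of 6, which carries the chain and gives 7. KOSiMe3 then attacks the acyl carbon of 7, O7' leaves and is capped by the Me3Si group, and carboxylate 8 displaces iodide 5-exo-tet (O1–C5 bond, final lactone ring). The closest known reaction types are the iodine atom-transfer radical cyclisation of allyl iodoacetates (which needs heat to reach the reactive ester rotamer), the silanolate cleavage of esters and the lactonisation of gamma-halo carboxylates. The only new stereocentre, C4, is controlled by C7': in the chair-like 5-exo transition state the aryl group sits pseudo-equatorial, so 7 should be the 4,5-trans lactone, which maps onto (4R) in 9, while the C7'–O bond is never broken and stays (S). The step needs 5-exo over 6-endo closure (secured by the unsubstituted vinyl terminus and the short tether), acyl attack over enolisation or substitution at CH2I or C7' (secured by the weakly basic silanolate, the reactive lactone carbonyl and the hindered secondary C7'), and closure by the carboxylate rather than by O7' (secured by silylation of O7').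

Step 5
Reactants: 10 4-(benzyloxy)-3-methoxybenzyl alcohol
Product: 11 4-(benzyloxy)-3-methoxybenzyl bromide
Conditions: PBr3, Et2O, 0 °C; used at once
Reagents that add atoms: phosphorus tribromide BrP(Br)Br
Why: Bromide should displace the phosphite ester of the primary benzylic alcohol (SN2) under conditions that leave the aryl benzyl ether intact.

Step 6
Reactants: 9 (R)-4-[(S)-(3,4-dimethoxyphenyl)(trimethylsilyloxy)methyl]dihydrofuran-2(3H)-one; 11 4-(benzyloxy)-3-methoxybenzyl bromide
Product: 14 (3R,4R)-3-[4-(benzyloxy)-3-methoxybenzyl]-4-[(S)-(3,4-dimethoxyphenyl)(hydroxy)methyl]dihydrofuran-2(3H)-one, via lithium enolate 12 (not isolated), via silyl ether 13 (not isolated)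
Conditions: LiN(SiMe3)2, THF, −78 °C; 11, DMPU, −78 → −40 °C; then 10 % aq. citric acid, THF, 0 °C
Reagents that add atoms: none
Why: In this lactone enolate alkylation the bromide should approach the enolate face anti to the bulky C4 substituent, setting C3 as (R) in the 3,4-trans series, and the mild acid wash removes the Me3Si group.

Step 7
Reactants: 14 (3R,4R)-3-[4-(benzyloxy)-3-methoxybenzyl]-4-[(S)-(3,4-dimethoxyphenyl)(hydroxy)methyl]dihydrofuran-2(3H)-one
Product: 15 (3R,4R)-4-[(S)-(3,4-dimethoxyphenyl)(hydroxy)methyl]-3-(4-hydroxy-3-methoxybenzyl)dihydrofuran-2(3H)-one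
Conditions: H2 (1 atm), Pd/C, EtOAc, 23 °C, stopped at consumption of 14
Reagents that add atoms: none
Why: Catalytic hydrogenolysis of the aryl benzyl ether should be much faster in neutral ethyl acetate than cleavage of the secondary C7'–OH, and it touches no stereocentre.

Compound list
1 | 3,4-dimethoxybenzaldehyde | COc1ccc(C=O)cc1OC | starting material
2 | vinylmagnesium bromide | C=C[Mg]Br | starting material
3 | rac-1-(3,4-dimethoxyphenyl)prop-2-en-1-ol | C=CC(O)c1ccc(OC)c(OC)c1 | intermediate
4 | (S)-1-(3,4-dimethoxyphenyl)prop-2-en-1-ol | C=C[C@H](O)c1ccc(OC)c(OC)c1 | intermediate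
5 | iodoacetic acid | OC(=O)CI | starting material
6 | (S)-1-(3,4-dimethoxyphenyl)prop-2-en-1-yl iodoacetate | C=C[C@H](OC(=O)CI)c1ccc(OC)c(OC)c1 | intermediate
7 | (4S,5S)-5-(3,4-dimethoxyphenyl)-4-(iodomethyl)dihydrofuran-2(3H)-one | O=C1C[C@H](CI)[C@@H](c2ccc(OC)c(OC)c2)O1 | intermediate
8 | potassium (3S,4S)-4-(3,4-dimethoxyphenyl)-3-(iodomethyl)-4-(trimethylsilyloxy)butanoate | [K+].[O-]C(=O)C[C@H](CI)[C@H](O[Si](C)(C)C)c1ccc(OC)c(OC)c1 | intermediate
9 | (R)-4-[(S)-(3,4-dimethoxyphenyl)(trimethylsilyloxy)methyl]dihydrofuran-2(3H)-one | O=C1C[C@H](CO1)[C@H](O[Si](C)(C)C)c2ccc(OC)c(OC)c2 | intermediate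
10 | 4-(benzyloxy)-3-methoxybenzyl alcohol | COc1cc(CO)ccc1OCc1ccccc1 | starting material
11 | 4-(benzyloxy)-3-methoxybenzyl bromide | COc1cc(CBr)ccc1OCc1ccccc1 | intermediate
12 | lithium enolate of 9 | [Li+].[O-]C1=C[C@H](CO1)[C@H](O[Si](C)(C)C)c2ccc(OC)c(OC)c2 | intermediate
13 | (3R,4R)-3-[4-(benzyloxy)-3-methoxybenzyl]-4-[(S)-(3,4-dimethoxyphenyl)(trimethylsilyloxy)methyl]dihydrofuran-2(3H)-one | COc1cc(C[C@H]2C(=O)OC[C@@H]2[C@H](O[Si](C)(C)C)c2ccc(OC)c(OC)c2)ccc1OCc1ccccc1 | intermediate
14 | (3R,4R)-3-[4-(benzyloxy)-3-methoxybenzyl]-4-[(S)-(3,4-dimethoxyphenyl)(hydroxy)methyl]dihydrofuran-2(3H)-one | COc1cc(C[C@H]2C(=O)OC[C@@H]2[C@H](O)c2ccc(OC)c(OC)c2)ccc1OCc1ccccc1 | intermediate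
15 | (3R,4R)-4-[(S)-(3,4-dimethoxyphenyl)(hydroxy)methyl]-3-(4-hydroxy-3-methoxybenzyl)dihydrofuran-2(3H)-one | COc1cc(C[C@H]2C(=O)OC[C@@H]2[C@H](O)c2ccc(OC)c(OC)c2)ccc1O | target

Total step count: 7. Longest linear sequence: 6 (steps 1, 2, 3, 4, 6, 7).

Steps most likely to fail

Step 4. Three things may go wrong.
- The ester may stay in its unreactive rotamer, so that the radical oligomerises before it cyclises.
- The hot allylic benzylic ester may ionise, which brings allylic transposition and erosion of enantiopurity.
- The facial selectivity of the ring closure may be modest.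

The fallback sets out from 4 and replaces the ester tether by an acetal tether (Ueno–Stork type). N-iodosuccinimide and ethyl vinyl ether at −20 °C should give the mixed iodoacetal F1. Its radical has neither a rotamer barrier nor an ionisable acyloxy group. Iodine atom-transfer cyclisation (Et3B, air, 23 °C) should then give the 2-ethoxy-4-(iodomethyl)tetrahydrofuran F2. Jones oxidation (CrO3/H2SO4, acetone, 0 °C) turns the acetal carbon into the lactone carbonyl. This comes back to the route at 7, now isolated, which is treated with KOSiMe3 as in step 4.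

Step 6. The trimethylsilyl group may be lost under the basic conditions. The lactone acyl group could then migrate to O7', and alkylation would occur in the wrong ring. Double alkylation is also possible. The fallback sets out from 9 and changes the protecting-group plan. Citric acid should free the hydroxy lactone F3, and TBSOTf with 2,6-lutidine should give the tert-butyldimethylsilyl ether F4. Alkylation with LiN(SiMe3)2 and 11 should give the trans-alkylated silyl ether F5. HF·pyridine in THF at 0 °C then comes back to the route at 14.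

Step 7. Over-reduction may occur, meaning hydrogenolysis of the electron-rich benzylic C7'–OH alongside the benzyl ether. The fallback sets out from 14 and shields the carbinol during the reduction. TESCl and imidazole should give the triethylsilyl ether F6, and H2 over Pd/C in EtOAc should give the free phenol silyl ether F7. Buffered HF·pyridine then comes back to the route at 15.

Further compounds
F1 | step 4 | (S)-4-[1-(1-ethoxy-2-iodoethoxy)prop-2-en-1-yl]-1,2-dimethoxybenzene (acetal epimers) | C=C[C@H](OC(CI)OCC)c1ccc(OC)c(OC)c1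
F2 | step 4 | (4S,5S)-5-(3,4-dimethoxyphenyl)-2-ethoxy-4-(iodomethyl)tetrahydrofuran (epimers at C2) | CCOC1C[C@H](CI)[C@@H](c2ccc(OC)c(OC)c2)O1
F3 | step 6 | (R)-4-[(S)-(3,4-dimethoxyphenyl)(hydroxy)methyl]dihydrofuran-2(3H)-one | O=C1C[C@H](CO1)[C@H](O)c2ccc(OC)c(OC)c2
F4 | step 6 | (R)-4-[(S)-(tert-butyldimethylsilyloxy)(3,4-dimethoxyphenyl)methyl]dihydrofuran-2(3H)-one | O=C1C[C@H](CO1)[C@H](O[Si](C)(C)C(C)(C)C)c2ccc(OC)c(OC)c2
F5 | step 6 | (3R,4R)-3-[4-(benzyloxy)-3-methoxybenzyl]-4-[(S)-(tert-butyldimethylsilyloxy)(3,4-dimethoxyphenyl)methyl]dihydrofuran-2(3H)-one | COc1cc(C[C@H]2C(=O)OC[C@@H]2[C@H](O[Si](C)(C)C(C)(C)C)c2ccc(OC)c(OC)c2)ccc1OCc1ccccc1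
F6 | step 7 | (3R,4R)-3-[4-(benzyloxy)-3-methoxybenzyl]-4-[(S)-(3,4-dimethoxyphenyl)(triethylsilyloxy)methyl]dihydrofuran-2(3H)-one | COc1cc(C[C@H]2C(=O)OC[C@@H]2[C@H](O[Si](CC)(CC)CC)c2ccc(OC)c(OC)c2)ccc1OCc1ccccc1
F7 | step 7 | (3R,4R)-4-[(S)-(3,4-dimethoxyphenyl)(triethylsilyloxy)methyl]-3-(4-hydroxy-3-methoxybenzyl)dihydrofuran-2(3H)-one | COc1cc(C[C@H]2C(=O)OC[C@@H]2[C@H](O[Si](CC)(CC)CC)c2ccc(OC)c(OC)c2)ccc1O
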